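**Retrosynthetic overview**

1. Target 32 comes from its tetra-O-benzyl ether 31 by hydrogenolysis; in 31 the hydroxyl on C2 of the catechol ring (ring B) is already free.
2. The route rests on that hydroxyl: the O–H on C2 of the 2,3-dihydroxy-4-methoxyphenyl ring, ortho to the carbon bonded to chroman C3, is a latent leaving group on chroman C4, and C4 is benzylic to the central ring, which carries a methoxy group ortho and an oxygen para to it. The C4–C4a bond and the pyran ring of the 3,4-diarylchroman are therefore made last, from the 2-aryl-2,3-dihydrobenzofuran 29, by ionising its C2–O1 bond and closing onto a tethered 3-(benzyloxy)phenyl ether.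
3. 29 comes from alcohol 27 and 3-(benzyloxy)phenol (Mitsunobu); 27 from ester 26; 26 from aryldiazoacetate 25 by enantioselective rhodium-carbenoid C–H insertion (furan ring); 25 from phenol ester 23 (ring B) and benzylic alcohol 16.
4. 16 (central ring plus the (R)-isoflavan) comes from diol 15 by copper-catalysed aryl ether closure; 15 from auxiliary-controlled alkylation of the orsellinate-derived imide 12 with benzylic bromide 4.
5. Ring order: isoflavan pyran ring (step 10), dihydrobenzofuran ring (step 17), diarylchroman pyran ring with loss of the furan ring (step 20).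

Key step: step 20

Assumption: Rh2(S-PTTL)4 (dirhodium tetrakis[N-phthaloyl-(S)-tert-leucinate]) is taken to give the cis (2R,3S) ester 26, the sense it shows with simpler 2-(benzyloxy)aryl diazoacetates; if this substrate reverses it, Rh2(R-PTTL)4 is used, and only C3 matters because step 20 erases C2.

**Route**

Step 1
Reactants: 1 2-bromo-4-hydroxybenzaldehyde
Product: 2 4-(benzyloxy)-2-bromobenzaldehyde
Conditions: BnBr, K2CO3, DMF, rt
Reagents that add atoms: benzyl bromide, BrCc1ccccc1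
Why: Williamson etherification of the only acidic hydroxyl, whose phenoxide is alkylated cleanly at oxygen.

Step 2
Reactants: 2 4-(benzyloxy)-2-bromobenzaldehyde
Product: 3 [4-(benzyloxy)-2-bromophenyl]methanol
Conditions: NaBH4, MeOH–THF, 0 °C
Reagents that add atoms: none
Why: Borohydride reduction of the aldehyde to the benzylic alcohol; the aryl bromide and the benzyl ether are inert to NaBH4.

Step 3
Reactants: 3 [4-(benzyloxy)-2-bromophenyl]methanol
Product: 4 4-(benzyloxy)-2-bromo-1-(bromomethyl)benzene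
Conditions: PBr3, CH2Cl2, 0 °C
Reagents that add atoms: phosphorus tribromide, BrP(Br)Br
Why: Bromination of a benzylic alcohol with PBr3 (SN2 on the phosphite ester); the para benzyloxy group makes the bromide labile, so it is used without storage.

Step 4
Reactants: 5 methyl 2,4-dihydroxy-6-methylbenzoate
Product: 6 methyl 4-(benzyloxy)-2-hydroxy-6-methylbenzoate
Conditions: BnBr (1.05 equiv), K2CO3, acetone, reflux
Reagents that add atoms: benzyl bromide, BrCc1ccccc1
Why: Regioselective Williamson etherification: the 2-hydroxyl is held in a hydrogen bond to the ester carbonyl, so one equivalent of benzyl bromide alkylates the 4-hydroxyl.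

Step 5
Reactants: 6 methyl 4-(benzyloxy)-2-hydroxy-6-methylbenzoate
Product: 7 methyl 4-(benzyloxy)-2-methoxy-6-methylbenzoate
Conditions: MeI, K2CO3, DMF, 50 °C
Reagents that add atoms: iodomethane, CI
Why: Williamson methylation of the remaining chelated phenol, which needs only the more forcing DMF conditions.

Step 6
Reactants: 7 methyl 4-(benzyloxy)-2-methoxy-6-methylbenzoate
Product: 9 2-[5-(benzyloxy)-3-methoxy-2-(methoxycarbonyl)phenyl]acetic acid, via lithiated toluate 8 (not isolated)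
Conditions: LiN(iPr)2 (2.1 equiv), THF, −78 °C; CO2; aq HCl
Reagents that add atoms: carbon dioxide, O=C=O
Why: Lateral lithiation of an ortho-toluate followed by carboxylation: the benzylic anion is stabilised by the adjacent ester, whose two ortho substituents keep it from being attacked at −78 °C.

Step 7
Reactants: 9 2-[5-(benzyloxy)-3-methoxy-2-(methoxycarbonyl)phenyl]acetic acid; 10 (4R)-4-benzyl-1,3-oxazolidin-2-one
Product: 12 methyl 2-{2-[(4R)-4-benzyl-2-oxo-1,3-oxazolidin-3-yl]-2-oxoethyl}-4-(benzyloxy)-6-methoxybenzoate, via mixed pivalic anhydride 11 (not isolated)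
Conditions: PivCl, Et3N, THF, −20 °C; then 10, LiCl, rt
Reagents that add atoms: none
Why: N-Acylation of the oxazolidinone through the pivalic mixed anhydride with LiCl assistance; the doubly ortho-substituted methyl benzoate is far less electrophilic and is untouched.

Step 8
Reactants: 12 methyl 2-{2-[(4R)-4-benzyl-2-oxo-1,3-oxazolidin-3-yl]-2-oxoethyl}-4-(benzyloxy)-6-methoxybenzoate; 4 4-(benzyloxy)-2-bromo-1-(bromomethyl)benzene
Product: 14 methyl 2-{(2R)-1-[(4R)-4-benzyl-2-oxo-1,3-oxazolidin-3-yl]-3-[4-(benzyloxy)-2-bromophenyl]-1-oxopropan-2-yl}-4-(benzyloxy)-6-methoxybenzoate, via sodium Z-enolate 13 (not isolated)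
Conditions: NaN(SiMe3)2, THF, −78 °C; then 4, −78 → −30 °C
Reagents that add atoms: none
Why: Evans asymmetric alkylation: the sodium Z-enolate is held planar by chelation to the oxazolidinone carbonyl and the benzylic bromide enters on the face away from the C4 benzyl group of the (R)-auxiliary, setting the (R) centre that becomes C3 of the isoflavan.

Step 9
Reactants: 14 methyl 2-{(2R)-1-[(4R)-4-benzyl-2-oxo-1,3-oxazolidin-3-yl]-3-[4-(benzyloxy)-2-bromophenyl]-1-oxopropan-2-yl}-4-(benzyloxy)-6-methoxybenzoate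
Product: 15 (2R)-2-[5-(benzyloxy)-2-(hydroxymethyl)-3-methoxyphenyl]-3-[4-(benzyloxy)-2-bromophenyl]propan-1-ol
Conditions: LiAlH4, THF, 0 °C → rt; aq NaOH work-up
Reagents that add atoms: none
Why: LiAlH4 reduction cleaves the imide to the primary alcohol with release of the auxiliary and reduces the hindered benzoate (or the isochromanone that the intermediate alkoxide may form from it) to the benzylic alcohol; hydride addition is faster than enolisation, so the stereocentre is kept.

Step 10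
Reactants: 15 (2R)-2-[5-(benzyloxy)-2-(hydroxymethyl)-3-methoxyphenyl]-3-[4-(benzyloxy)-2-bromophenyl]propan-1-ol
Product: 16 {4-(benzyloxy)-2-[(3R)-7-(benzyloxy)-3,4-dihydro-2H-chromen-3-yl]-6-methoxyphenyl}methanol
Conditions: CuI (10 mol %), 3,4,7,8-tetramethyl-1,10-phenanthroline (20 mol %), Cs2CO3, toluene, 110 °C
Reagents that add atoms: none
Why: Ullmann-type copper-catalysed intramolecular C–O coupling: only the aliphatic hydroxyl can reach the aryl bromide through a six-membered ring (the benzylic hydroxyl would need an eight-membered one), which closes the isoflavan pyran ring.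

Step 11
Reactants: 17 2,3-dihydroxy-4-methoxybenzaldehyde
Product: 18 3-(benzyloxy)-2-hydroxy-4-methoxybenzaldehyde
Conditions: NaH (2.2 equiv), DMSO, rt; then BnBr (1.0 equiv)
Reagents that add atoms: benzyl bromide, BrCc1ccccc1
Why: Dianion alkylation: the phenoxide at C3 is not conjugated to the formyl group and is the more nucleophilic, so one equivalent of benzyl bromide etherifies O3 and leaves the chelated O2 free.

Step 12
Reactants: 18 3-(benzyloxy)-2-hydroxy-4-methoxybenzaldehyde
Product: 19 3-(benzyloxy)-4-methoxy-2-(methoxymethoxy)benzaldehyde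
Conditions: NaH, MOMCl, DMF, 0 °C → rt
Reagents that add atoms: chloromethyl methyl ether, COCCl
Why: Williamson-type acetalisation of the sodium phenoxide masks O2 for the base-mediated homologation that follows.

Step 13
Reactants: 19 3-(benzyloxy)-4-methoxy-2-(methoxymethoxy)benzaldehyde
Product: 21 2-[3-(benzyloxy)-4-methoxy-2-(methoxymethoxy)phenyl]acetonitrile, via tosylvinyl formamide 20 (not isolated)
Conditions: TosMIC, KOtBu, DME, −40 °C; then MeOH, reflux
Reagents that add atoms: p-toluenesulfonylmethyl isocyanide (TosMIC), Cc1ccc(cc1)S(=O)(=O)C[N+]#[C-]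
Why: Van Leusen reductive cyanation: TosMIC adds to the aldehyde, the oxazoline opens to the vinylformamide, and methanolysis with loss of sulfinate gives the arylacetonitrile under basic conditions that the benzyl and methoxymethyl ethers tolerate.

Step 14
Reactants: 21 2-[3-(benzyloxy)-4-methoxy-2-(methoxymethoxy)phenyl]acetonitrile
Product: 23 methyl 2-[3-(benzyloxy)-2-hydroxy-4-methoxyphenyl]acetate, via imidate hydrochloride 22 (not isolated)
Conditions: HCl (3 M in MeOH), 0 °C → rt; then H2O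
Reagents that add atoms: methanol, CO; water, O
Why: Pinner methanolysis of the nitrile through the imidate, whose hydrolysis gives the methyl ester, while the same methanolic HCl cleaves the methoxymethyl acetal; any benzofuran-2(3H)-one formed by lactonisation is reopened by the acidic methanol, and the benzyl aryl ether survives at room temperature.

Step 15
Reactants: 16 {4-(benzyloxy)-2-[(3R)-7-(benzyloxy)-3,4-dihydro-2H-chromen-3-yl]-6-methoxyphenyl}methanol; 23 methyl 2-[3-(benzyloxy)-2-hydroxy-4-methoxyphenyl]acetate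
Product: 24 methyl 2-[3-(benzyloxy)-2-({4-(benzyloxy)-2-[(3R)-7-(benzyloxy)-3,4-dihydro-2H-chromen-3-yl]-6-methoxyphenyl}methoxy)-4-methoxyphenyl]acetate
Conditions: PPh3, DIAD, toluene, 0 °C → rt
Reagents that add atoms: none
Why: Mitsunobu etherification: the benzylic alcohol is activated as its oxyphosphonium salt and displaced by the phenoxide at oxygen, which avoids isolating an unstable 2,4-dialkoxybenzyl halide.

Step 16
Reactants: 24 methyl 2-[3-(benzyloxy)-2-({4-(benzyloxy)-2-[(3R)-7-(benzyloxy)-3,4-dihydro-2H-chromen-3-yl]-6-methoxyphenyl}methoxy)-4-methoxyphenyl]acetate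
Product: 25 methyl 2-[3-(benzyloxy)-2-({4-(benzyloxy)-2-[(3R)-7-(benzyloxy)-3,4-dihydro-2H-chromen-3-yl]-6-methoxyphenyl}methoxy)-4-methoxyphenyl]-2-diazoacetate
Conditions: p-ABSA, DBU, MeCN, 0 °C → rt
Reagents that add atoms: 4-acetamidobenzenesulfonyl azide (p-ABSA), CC(=O)Nc1ccc(cc1)S(=O)(=O)N=[N+]=[N-]
Why: Regitz diazo transfer to the arylacetate, whose benzylic C–H is acidic enough for DBU; no other acidic methylene is present.

Step 17
Reactants: 25 methyl 2-[3-(benzyloxy)-2-({4-(benzyloxy)-2-[(3R)-7-(benzyloxy)-3,4-dihydro-2H-chromen-3-yl]-6-methoxyphenyl}methoxy)-4-methoxyphenyl]-2-diazoacetate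
Product: 26 methyl (2R,3S)-7-(benzyloxy)-2-{4-(benzyloxy)-2-[(3R)-7-(benzyloxy)-3,4-dihydro-2H-chromen-3-yl]-6-methoxyphenyl}-6-methoxy-2,3-dihydro-1-benzofuran-3-carboxylate (2,3-cis)
Conditions: Rh2(S-PTTL)4 (2 mol %), toluene, −60 °C
Reagents that add atoms: none
Why: Intramolecular C–H insertion of the donor/acceptor rhodium carbenoid into the benzylic C–H next to the ether oxygen (activated further by the ortho methoxy and para benzyloxy groups) closes the five-membered ring; the chiral phthalimido carboxylate ligands select the carbenoid face and the cis arrangement, setting C3 as S and C2 as R.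

Step 18
Reactants: 26 methyl (2R,3S)-7-(benzyloxy)-2-{4-(benzyloxy)-2-[(3R)-7-(benzyloxy)-3,4-dihydro-2H-chromen-3-yl]-6-methoxyphenyl}-6-methoxy-2,3-dihydro-1-benzofuran-3-carboxylate
Product: 27 [(2R,3R)-7-(benzyloxy)-2-{4-(benzyloxy)-2-[(3R)-7-(benzyloxy)-3,4-dihydro-2H-chromen-3-yl]-6-methoxyphenyl}-6-methoxy-2,3-dihydro-1-benzofuran-3-yl]methanol (2,3-cis)
Conditions: LiAlH4, THF, −40 → 0 °C
Reagents that add atoms: none
Why: LiAlH4 reduction of the ester at low temperature, where hydride addition outruns enolisation so the C3 centre is not epimerised (the descriptor changes from S to R only through priorities); benzyl ethers are inert.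

Step 19
Reactants: 27 [(2R,3R)-7-(benzyloxy)-2-{4-(benzyloxy)-2-[(3R)-7-(benzyloxy)-3,4-dihydro-2H-chromen-3-yl]-6-methoxyphenyl}-6-methoxy-2,3-dihydro-1-benzofuran-3-yl]methanol; 28 3-(benzyloxy)phenol
Product: 29 (2R,3R)-7-(benzyloxy)-3-{[3-(benzyloxy)phenoxy]methyl}-2-{4-(benzyloxy)-2-[(3R)-7-(benzyloxy)-3,4-dihydro-2H-chromen-3-yl]-6-methoxyphenyl}-6-methoxy-2,3-dihydro-1-benzofuran (2,3-cis)
Conditions: PPh3, DIAD, THF, 0 → 40 °C
Reagents that add atoms: none
Why: Mitsunobu etherification of the primary alcohol with the phenol; no stereocentre is involved.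

Step 20
Reactants: 29 (2R,3R)-7-(benzyloxy)-3-{[3-(benzyloxy)phenoxy]methyl}-2-{4-(benzyloxy)-2-[(3R)-7-(benzyloxy)-3,4-dihydro-2H-chromen-3-yl]-6-methoxyphenyl}-6-methoxy-2,3-dihydro-1-benzofuran
Product: 31 2-(benzyloxy)-6-[(3R,4S)-7-(benzyloxy)-4-{4-(benzyloxy)-2-[(3R)-7-(benzyloxy)-3,4-dihydro-2H-chromen-3-yl]-6-methoxyphenyl}-3,4-dihydro-2H-chromen-3-yl]-3-methoxyphenol (3,4-trans), via ring-opened benzylic cation 30 (not isolated)
Conditions: BF3·OEt2 (1.5 equiv), CH2Cl2, −78 → −20 °C; aq NaHCO3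
Reagents that add atoms: none
Why: Proposed new method: BF3 binds O1 of the dihydrobenzofuran, the benzylic C2–O1 bond ionises to cation 30 (stabilised by the ortho methoxy and para benzyloxy groups of the central ring), and the tethered 3-(benzyloxy)phenyl ether attacks it para to its benzyloxy group to form C4–C4a. The closest known reactions are the Friedel–Crafts cycloalkylation of 1-aryl-3-aryloxypropyl cations to 4-arylchromans and the acid-induced C2 epimerisation of 2-aryl-2,3-dihydrobenzofurans through such ring-opened cations; joining the two in one operation is the untested part. The pyran ring closes as a six-membered electrophilic aromatic substitution, both carbons of the attacking arene C=C ending in the new ring (6-endo on the arene), through a half-chair. The new C4 centre is controlled by the existing C3 centre: with C3–H eclipsing the planar cation to avoid allylic strain with the flanking ortho substituent, the arene adds to the face that leaves both aryl groups pseudo-equatorial, so the (3R,4S) trans product should form from either C2 epimer. The step needs ring closure to outrun proton loss or hydride shift at C3, and attack at the ether carbon para rather than ortho to the benzyloxy group; the low temperature, the reversibility of phenoxide re-closure against irreversible arylation, and the crowding of the position between the two ether oxygens secure these. The ring B hydroxyl is released free and no other group is changed.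

Step 21
Reactants: 31 2-(benzyloxy)-6-[(3R,4S)-7-(benzyloxy)-4-{4-(benzyloxy)-2-[(3R)-7-(benzyloxy)-3,4-dihydro-2H-chromen-3-yl]-6-methoxyphenyl}-3,4-dihydro-2H-chromen-3-yl]-3-methoxyphenol
Product: 32 3-[(3R,4S)-7-hydroxy-4-{4-hydroxy-2-[(3R)-7-hydroxy-3,4-dihydro-2H-chromen-3-yl]-6-methoxyphenyl}-3,4-dihydro-2H-chromen-3-yl]-6-methoxybenzene-1,2-diol (CNP0227211.1)
Conditions: H2 (1 atm), 10% Pd/C, EtOAc–MeOH (degassed), rt
Reagents that add atoms: none
Why: Hydrogenolysis of the four benzyl aryl ethers over Pd/C; the methyl ethers, the chroman C–O bonds and the three stereocentres are not affected.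

**Compound list**

1 | 2-bromo-4-hydroxybenzaldehyde | O=Cc1ccc(O)cc1Br | starting material
2 | 4-(benzyloxy)-2-bromobenzaldehyde | O=Cc1ccc(OCc2ccccc2)cc1Br | intermediate
3 | [4-(benzyloxy)-2-bromophenyl]methanol | OCc1ccc(OCc2ccccc2)cc1Br | intermediate
4 | 4-(benzyloxy)-2-bromo-1-(bromomethyl)benzene | BrCc1ccc(OCc2ccccc2)cc1Br | intermediate
5 | methyl 2,4-dihydroxy-6-methylbenzoate | COC(=O)c1c(C)cc(O)cc1O | starting material
6 | methyl 4-(benzyloxy)-2-hydroxy-6-methylbenzoate | COC(=O)c1c(C)cc(OCc2ccccc2)cc1O | intermediate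
7 | methyl 4-(benzyloxy)-2-methoxy-6-methylbenzoate | COC(=O)c1c(C)cc(OCc2ccccc2)cc1OC | intermediate
8 | methyl 4-(benzyloxy)-2-(lithiomethyl)-6-methoxybenzoate | COC(=O)c1c(C[Li])cc(OCc2ccccc2)cc1OC | intermediate (not isolated)
9 | 2-[5-(benzyloxy)-3-methoxy-2-(methoxycarbonyl)phenyl]acetic acid | COC(=O)c1c(CC(=O)O)cc(OCc2ccccc2)cc1OC | intermediate
10 | (4R)-4-benzyl-1,3-oxazolidin-2-one | O=C1N[C@H](Cc2ccccc2)CO1 | starting material
11 | 2-[5-(benzyloxy)-3-methoxy-2-(methoxycarbonyl)phenyl]acetic pivalic anhydride | COC(=O)c1c(CC(=O)OC(=O)C(C)(C)C)cc(OCc2ccccc2)cc1OC | intermediate (not isolated)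
12 | methyl 2-{2-[(4R)-4-benzyl-2-oxo-1,3-oxazolidin-3-yl]-2-oxoethyl}-4-(benzyloxy)-6-methoxybenzoate | COC(=O)c1c(CC(=O)N2C(=O)OC[C@H]2Cc2ccccc2)cc(OCc2ccccc2)cc1OC | intermediate
13 | sodium (Z)-enolate of 12 | [Na+].[O-]/C(=C\c1cc(OCc2ccccc2)cc(OC)c1C(=O)OC)N1C(=O)OC[C@H]1Cc1ccccc1 | intermediate (not isolated)
14 | methyl 2-{(2R)-1-[(4R)-4-benzyl-2-oxo-1,3-oxazolidin-3-yl]-3-[4-(benzyloxy)-2-bromophenyl]-1-oxopropan-2-yl}-4-(benzyloxy)-6-methoxybenzoate | COC(=O)c1c(OC)cc(OCc2ccccc2)cc1[C@@H](Cc1ccc(OCc2ccccc2)cc1Br)C(=O)N1C(=O)OC[C@H]1Cc1ccccc1 | intermediate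
15 | (2R)-2-[5-(benzyloxy)-2-(hydroxymethyl)-3-methoxyphenyl]-3-[4-(benzyloxy)-2-bromophenyl]propan-1-ol | OCc1c(OC)cc(OCc2ccccc2)cc1[C@@H](Cc1ccc(OCc2ccccc2)cc1Br)CO | intermediate
16 | {4-(benzyloxy)-2-[(3R)-7-(benzyloxy)-3,4-dihydro-2H-chromen-3-yl]-6-methoxyphenyl}methanol | OCc1c(OC)cc(OCc2ccccc2)cc1[C@@H]1COc2cc(OCc3ccccc3)ccc2C1 | intermediate
17 | 2,3-dihydroxy-4-methoxybenzaldehyde | COc1ccc(C=O)c(O)c1O | starting material
18 | 3-(benzyloxy)-2-hydroxy-4-methoxybenzaldehyde | COc1ccc(C=O)c(O)c1OCc1ccccc1 | intermediate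
19 | 3-(benzyloxy)-4-methoxy-2-(methoxymethoxy)benzaldehyde | COCOc1c(C=O)ccc(OC)c1OCc1ccccc1 | intermediate
20 | N-{2-[3-(benzyloxy)-4-methoxy-2-(methoxymethoxy)phenyl]-1-(4-methylbenzenesulfonyl)ethenyl}formamide (alkene geometry not defined) | O=CNC(=Cc1ccc(OC)c(OCc2ccccc2)c1OCOC)S(=O)(=O)c1ccc(C)cc1 | intermediate (not isolated)
21 | 2-[3-(benzyloxy)-4-methoxy-2-(methoxymethoxy)phenyl]acetonitrile | N#CCc1ccc(OC)c(OCc2ccccc2)c1OCOC | intermediate
22 | methyl 2-[3-(benzyloxy)-2-hydroxy-4-methoxyphenyl]ethanimidate hydrochloride | COC(=[NH2+])Cc1ccc(OC)c(OCc2ccccc2)c1O.[Cl-] | intermediate (not isolated)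
23 | methyl 2-[3-(benzyloxy)-2-hydroxy-4-methoxyphenyl]acetate | COC(=O)Cc1ccc(OC)c(OCc2ccccc2)c1O | intermediate
24 | methyl 2-[3-(benzyloxy)-2-({4-(benzyloxy)-2-[(3R)-7-(benzyloxy)-3,4-dihydro-2H-chromen-3-yl]-6-methoxyphenyl}methoxy)-4-methoxyphenyl]acetate | COC(=O)Cc1ccc(OC)c(OCc2ccccc2)c1OCc1c(OC)cc(OCc2ccccc2)cc1[C@@H]1COc2cc(OCc3ccccc3)ccc2C1 | intermediate
25 | methyl 2-[3-(benzyloxy)-2-({4-(benzyloxy)-2-[(3R)-7-(benzyloxy)-3,4-dihydro-2H-chromen-3-yl]-6-methoxyphenyl}methoxy)-4-methoxyphenyl]-2-diazoacetate | COC(=O)C(=[N+]=[N-])c1ccc(OC)c(OCc2ccccc2)c1OCc1c(OC)cc(OCc2ccccc2)cc1[C@@H]1COc2cc(OCc3ccccc3)ccc2C1 | intermediate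
26 | methyl (2R,3S)-7-(benzyloxy)-2-{4-(benzyloxy)-2-[(3R)-7-(benzyloxy)-3,4-dihydro-2H-chromen-3-yl]-6-methoxyphenyl}-6-methoxy-2,3-dihydro-1-benzofuran-3-carboxylate (2,3-cis) | COc1ccc2c(c1OCc1ccccc1)O[C@@H](c1c(OC)cc(OCc3ccccc3)cc1[C@@H]1COc3cc(OCc4ccccc4)ccc3C1)[C@H]2C(=O)OC | intermediate
27 | [(2R,3R)-7-(benzyloxy)-2-{4-(benzyloxy)-2-[(3R)-7-(benzyloxy)-3,4-dihydro-2H-chromen-3-yl]-6-methoxyphenyl}-6-methoxy-2,3-dihydro-1-benzofuran-3-yl]methanol (2,3-cis) | COc1ccc2c(c1OCc1ccccc1)O[C@@H](c1c(OC)cc(OCc3ccccc3)cc1[C@@H]1COc3cc(OCc4ccccc4)ccc3C1)[C@H]2CO | intermediate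
28 | 3-(benzyloxy)phenol | Oc1cccc(OCc2ccccc2)c1 | starting material
29 | (2R,3R)-7-(benzyloxy)-3-{[3-(benzyloxy)phenoxy]methyl}-2-{4-(benzyloxy)-2-[(3R)-7-(benzyloxy)-3,4-dihydro-2H-chromen-3-yl]-6-methoxyphenyl}-6-methoxy-2,3-dihydro-1-benzofuran (2,3-cis) | COc1ccc2c(c1OCc1ccccc1)O[C@@H](c1c(OC)cc(OCc3ccccc3)cc1[C@@H]1COc3cc(OCc4ccccc4)ccc3C1)[C@H]2COc1cccc(OCc2ccccc2)c1 | intermediate (key-step precursor)
30 | ring-opened zwitterion: benzylic cation on the central ring, ring B phenoxide bound to BF3, C3 centre retained | COc1ccc([C@H](COc2cccc(OCc3ccccc3)c2)[CH+]c2c(OC)cc(OCc3ccccc3)cc2[C@@H]2COc3cc(OCc4ccccc4)ccc3C2)c(O[B-](F)(F)F)c1OCc1ccccc1 | intermediate (not isolated)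
31 | 2-(benzyloxy)-6-[(3R,4S)-7-(benzyloxy)-4-{4-(benzyloxy)-2-[(3R)-7-(benzyloxy)-3,4-dihydro-2H-chromen-3-yl]-6-methoxyphenyl}-3,4-dihydro-2H-chromen-3-yl]-3-methoxyphenol (3,4-trans) | COc1ccc([C@@H]2COc3cc(OCc4ccccc4)ccc3[C@H]2c2c(OC)cc(OCc3ccccc3)cc2[C@@H]2COc3cc(OCc4ccccc4)ccc3C2)c(O)c1OCc1ccccc1 | intermediate (key-step product)
32 | 3-[(3R,4S)-7-hydroxy-4-{4-hydroxy-2-[(3R)-7-hydroxy-3,4-dihydro-2H-chromen-3-yl]-6-methoxyphenyl}-3,4-dihydro-2H-chromen-3-yl]-6-methoxybenzene-1,2-diol | COc1ccc([C@@H]2COc3cc(O)ccc3[C@H]2c2c(OC)cc(O)cc2[C@@H]2COc3cc(O)ccc3C2)c(O)c1O | target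

**Totals and risks**

Total step count: 21. Longest linear sequence: 14 steps (steps 4–10, then 15–21, from methyl 2,4-dihydroxy-6-methylbenzoate).

Steps most likely to fail:

1. Step 20 (ring switch). After ionisation the cation may shed the proton on C3 or take a hydride from it faster than the arene closes, which would erode the C3 centre. Alternatively, phenoxide re-closure may hold the material as dihydrobenzofuran until benzyl ethers begin to cleave. The fallback uses known chemistry, sets out from 23 and 16 and comes back at 31. It closes the same chroman from an open-chain benzylic alcohol whose ring B oxygen is capped, so that no furan can form and the established acid-mediated cycloalkylation of 1-aryl-3-aryloxypropan-1-ols applies. Phenol 23 is allylated (allyl bromide, K2CO3) to methyl 2-[3-(benzyloxy)-4-methoxy-2-(prop-2-en-1-yloxy)phenyl]acetate F1, which is saponified (LiOH) to the acid F2. F2 is joined to (4S)-4-benzyl-1,3-oxazolidin-2-one through its pivalic mixed anhydride to give the imide F3. Alcohol 16 is oxidised with MnO2 to the aldehyde F4. The dibutylboron enolate of F3 (Bu2BOTf, iPr2NEt) adds to F4 to give the Evans syn aldol F5, the auxiliary fixing the carbon that becomes chroman C3. LiBH4 releases the diol F6, and Mitsunobu etherification of its primary hydroxyl with 28 gives the aryl ether F7. BF3·OEt2 in CH2Cl2 at −78 °C ionises the benzylic alcohol of F7 and the arene closes to the O-allyl chroman F8. Pd(PPh3)4 and morpholine remove the allyl group to give 31.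

2. Step 17 (C–H insertion). The benzylic C–H to be inserted is flanked by two ortho substituents, so insertion may be slow enough for carbene dimerisation to intervene, or the catalyst may control the C3 centre poorly against the resident isoflavan centre. The fallback sets out from 23 and 16 and comes back at 29. It takes the open-chain aryl ether F7 of the previous fallback, in which C3 was set by the aldol auxiliary, and removes the allyl group with Pd(PPh3)4 and morpholine to give the phenol F9. Mitsunobu cyclodehydration (PPh3, DIAD) then closes the furan ring by O-alkylation at the benzylic carbinol. Inversion there gives 29, and any ion-pair leakage gives its trans C2 epimer F10, which serves equally in step 20.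

3. Step 15 (Mitsunobu coupling of the two fragments). The oxyphosphonium salt of the very electron-rich, doubly ortho-substituted benzylic alcohol may ionise and alkylate the phenol ring at carbon, or the two hindered partners may fail to couple. The fallback sets out from 16 and comes back at 24. Alcohol 16 is converted with methanesulfonyl chloride, Et3N and LiCl at 0 °C into the benzylic chloride F11, which is used at once to O-alkylate 23 with K2CO3 in DMF, a Williamson etherification in which the phenoxide reacts at oxygen.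

**Further compounds**

F1 | step 20 | methyl 2-[3-(benzyloxy)-4-methoxy-2-(prop-2-en-1-yloxy)phenyl]acetate | COC(=O)Cc1ccc(OC)c(OCc2ccccc2)c1OCC=C
F2 | step 20 | 2-[3-(benzyloxy)-4-methoxy-2-(prop-2-en-1-yloxy)phenyl]acetic acid | OC(=O)Cc1ccc(OC)c(OCc2ccccc2)c1OCC=C
F3 | step 20 | (4S)-4-benzyl-3-{2-[3-(benzyloxy)-4-methoxy-2-(prop-2-en-1-yloxy)phenyl]acetyl}-1,3-oxazolidin-2-one | C=CCOc1c(CC(=O)N2C(=O)OC[C@@H]2Cc2ccccc2)ccc(OC)c1OCc1ccccc1
F4 | step 20 | 4-(benzyloxy)-2-[(3R)-7-(benzyloxy)-3,4-dihydro-2H-chromen-3-yl]-6-methoxybenzaldehyde | O=Cc1c(OC)cc(OCc2ccccc2)cc1[C@@H]1COc2cc(OCc3ccccc3)ccc2C1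
F5 | step 20 | (4S)-4-benzyl-3-[(2S,3S)-3-{4-(benzyloxy)-2-[(3R)-7-(benzyloxy)-3,4-dihydro-2H-chromen-3-yl]-6-methoxyphenyl}-2-[3-(benzyloxy)-4-methoxy-2-(prop-2-en-1-yloxy)phenyl]-3-hydroxypropanoyl]-1,3-oxazolidin-2-one | C=CCOc1c(OCc2ccccc2)c(OC)ccc1[C@H](C(=O)N1C(=O)OC[C@@H]1Cc1ccccc1)[C@H](O)c1c(OC)cc(OCc2ccccc2)cc1[C@@H]1COc2cc(OCc3ccccc3)ccc2C1
F6 | step 20 | (1S,2R)-1-{4-(benzyloxy)-2-[(3R)-7-(benzyloxy)-3,4-dihydro-2H-chromen-3-yl]-6-methoxyphenyl}-2-[3-(benzyloxy)-4-methoxy-2-(prop-2-en-1-yloxy)phenyl]propane-1,3-diol | C=CCOc1c(OCc2ccccc2)c(OC)ccc1[C@H](CO)[C@H](O)c1c(OC)cc(OCc2ccccc2)cc1[C@@H]1COc2cc(OCc3ccccc3)ccc2C1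
F7 | step 20 | (1S,2R)-1-{4-(benzyloxy)-2-[(3R)-7-(benzyloxy)-3,4-dihydro-2H-chromen-3-yl]-6-methoxyphenyl}-2-[3-(benzyloxy)-4-methoxy-2-(prop-2-en-1-yloxy)phenyl]-3-[3-(benzyloxy)phenoxy]propan-1-ol | C=CCOc1c(OCc2ccccc2)c(OC)ccc1[C@H](COc1cccc(OCc2ccccc2)c1)[C@H](O)c1c(OC)cc(OCc2ccccc2)cc1[C@@H]1COc2cc(OCc3ccccc3)ccc2C1
F8 | step 20 | (3R,4S)-7-(benzyloxy)-4-{4-(benzyloxy)-2-[(3R)-7-(benzyloxy)-3,4-dihydro-2H-chromen-3-yl]-6-methoxyphenyl}-3-[3-(benzyloxy)-4-methoxy-2-(prop-2-en-1-yloxy)phenyl]-3,4-dihydro-2H-chromene | COc1ccc([C@@H]2COc3cc(OCc4ccccc4)ccc3[C@H]2c2c(OC)cc(OCc3ccccc3)cc2[C@@H]2COc3cc(OCc4ccccc4)ccc3C2)c(OCC=C)c1OCc1ccccc1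
F9 | step 17 | (1S,2R)-1-{4-(benzyloxy)-2-[(3R)-7-(benzyloxy)-3,4-dihydro-2H-chromen-3-yl]-6-methoxyphenyl}-2-[3-(benzyloxy)-2-hydroxy-4-methoxyphenyl]-3-[3-(benzyloxy)phenoxy]propan-1-ol | Oc1c(OCc2ccccc2)c(OC)ccc1[C@H](COc1cccc(OCc2ccccc2)c1)[C@H](O)c1c(OC)cc(OCc2ccccc2)cc1[C@@H]1COc2cc(OCc3ccccc3)ccc2C1
F10 | step 17 | (2S,3R)-7-(benzyloxy)-3-{[3-(benzyloxy)phenoxy]methyl}-2-{4-(benzyloxy)-2-[(3R)-7-(benzyloxy)-3,4-dihydro-2H-chromen-3-yl]-6-methoxyphenyl}-6-methoxy-2,3-dihydro-1-benzofuran (2,3-trans) | COc1ccc2c(c1OCc1ccccc1)O[C@H](c1c(OC)cc(OCc3ccccc3)cc1[C@@H]1COc3cc(OCc4ccccc4)ccc3C1)[C@H]2COc1cccc(OCc2ccccc2)c1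
F11 | step 15 | (3R)-7-(benzyloxy)-3-[5-(benzyloxy)-2-(chloromethyl)-3-methoxyphenyl]-3,4-dihydro-2H-chromene | ClCc1c(OC)cc(OCc2ccccc2)cc1[C@@H]1COc2cc(OCc3ccccc3)ccc2C1
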